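Ring A is disconnected at C4a–C5 and C8–C8a. The key step exploits the four contiguous oxygen-bearing carbons C5–C8 of ring A, which map onto the ring carbons of dimethyl squarate, while C8a and C4a are C2 and C3 of a preformed 6-aryl-4-pyranone (rings C and B). Heating racemic precursor 11, a 4-hydroxy-2,3-dimethoxycyclobutenone carrying the pyranon-2-yl group on its carbinol carbon, gives a vinylketene that closes onto pyranone C3, forging C4a–C5 and the benzo ring as the 5,8-diol 6,7-dimethyl ether 14. Because the 5-oxygen and O1 both flank C4a, acid-mediated opening and reclosure of ring C then transposes this into the target's 5,6-diol 7,8-dimethyl ether.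

Key step: step 5

Remark: the target SMILES holds no stereocentre or other stereogenic element, so it is one achiral compound and no enantiocontrol is needed; the only stereocentres on the way (carbinol carbon of 11, C4a of transient 13) are racemic and are erased in step 5.

Step 1
Reactants: 1 3-hydroxy-4-methoxyacetophenone; 2 benzyl bromide
Product: 3 3-benzyloxy-4-methoxyacetophenone
Conditions: K2CO3, DMF, 60 °C
Reagents that add atoms: benzyl bromide BrCc1ccccc1
Why: Williamson ether synthesis: carbonate deprotonates the only acidic site, the phenol, and the phenoxide displaces bromide from the benzylic halide while the methyl ketone stays untouched.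

Step 2
Reactants: 3 3-benzyloxy-4-methoxyacetophenone; 4 ethyl acetate
Product: 5 1-(3-benzyloxy-4-methoxyphenyl)butane-1,3-dione
Conditions: NaH, EtOAc (excess), THF, 0 °C to reflux; then aq. HCl
Reagents that add atoms: ethyl acetate CCOC(C)=O
Why: Crossed Claisen condensation: the sodium enolate of the methyl ketone is acylated by ethyl acetate and the otherwise unfavourable equilibrium is pulled over by irreversible formation of the stabilised diketonate, the two aryl ethers being inert to sodium hydride.

Step 3
Reactants: 5 1-(3-benzyloxy-4-methoxyphenyl)butane-1,3-dione; 6 ethyl formate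
Product: 8 2-(3-benzyloxy-4-methoxyphenyl)-4H-pyran-4-one, via formyl diketone 7 (not isolated)
Conditions: LDA (3.2 equiv), THF, −78 to 0 °C; HCO2Et, −78 °C to rt; 3 M HCl; crude 7, TsOH·H2O (cat.), toluene, 80 °C
Reagents that add atoms: ethyl formate CCOC=O
Why: Terminal acylation of a 1,3-diketone dianion (Hauser-type γ-functionalisation): after the central CH2 is deprotonated the second lithiation can only occur at the methyl group, this more reactive carbanion is formylated by ethyl formate, and acid then cyclodehydrates the 1,3,5-tricarbonyl compound 7 (enol oxygen onto the aldehyde, loss of water) to the γ-pyrone.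

Step 4
Reactants: 8 2-(3-benzyloxy-4-methoxyphenyl)-4H-pyran-4-one; 9 dimethyl squarate
Product: 11 (±)-4-[6-(3-benzyloxy-4-methoxyphenyl)-4-oxo-4H-pyran-2-yl]-4-hydroxy-2,3-dimethoxycyclobut-2-en-1-one, via 6-lithiopyranone 10 (not isolated)
Conditions: LiTMP (from TMPH, n-BuLi), THF, −78 °C, 8 added to the base, 15 min; cannula into 9 (1.3 equiv), THF, −78 °C; sat. aq. NH4Cl
Reagents that add atoms: dimethyl squarate COC1=C(OC)C(=O)C1=O
Why: Deprotonative lithiation of the sp2 C–H next to the ring oxygen (C6, acidified by O1 and by its β-relationship to the carbonyl, as in the C2-lithiation of chromones and the C6-lithiation of uracils with hindered lithium amides) gives 10, which adds 1,2 to one of the two equivalent carbonyl groups of the squarate at −78 °C as aryl- and heteroaryllithiums generally do; the carbinol stereocentre forms as a racemate and is erased in step 5.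

Step 5
Reactants: 11 (±)-4-[6-(3-benzyloxy-4-methoxyphenyl)-4-oxo-4H-pyran-2-yl]-4-hydroxy-2,3-dimethoxycyclobut-2-en-1-one
Product: 14 2-(3-benzyloxy-4-methoxyphenyl)-5,8-dihydroxy-6,7-dimethoxychromen-4-one, via vinylketene 12 (not isolated), via ring-fused dienone 13 (not isolated)
Conditions: degassed toluene, 110 °C, Ar; aq. Na2S2O4 wash
Reagents that add atoms: none
Why: Thermal conrotatory 4π opening breaks the bond between the carbinol carbon and the carbonyl carbon of the cyclobutenone and gives vinylketene 12, whose ketene carbon then bonds to pyranone C3 in a 6π electrocyclisation that forms C4a–C5; enolisation of the resulting dienone 13 (loss of the doubly activated 4a-H) aromatises ring A. The closest known reaction type is the Moore-type thermal ring expansion of 4-alkenyl-, 4-aryl- and 4-heteroaryl-4-hydroxycyclobutenones to hydroquinones, applied here with the C2=C3 enol-ether bond of a γ-pyrone as the 2π partner. Ring A, the only ring closed, arises by thermally allowed disrotatory 6π electrocyclic closure of the triene C4a=C8a–C8=C7–C6=C5 (the ketene C=C being the third double bond), so that all six carbons lie in the new carbocycle. The step needs torquoselectivity, secured by the donor hydroxyl, which rotates outward and thereby turns the pyranonyl group inward next to the ketene and keeps the OH from lactonising onto it; the site of closure is unambiguous because C3 is the only carbon neighbour of the attachment carbon (the other neighbour is O1) and it is the nucleophilic β-carbon of the enol ether, matched to the electrophilic ketene carbon. No stereocentre is created in the product: the racemic carbinol carbon becomes aromatic C8 and the transient C4a centre of 13 disappears on tautomerisation. Degassed solvent and a dithionite wash should hold the product at the hydroquinone oxidation level.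

Step 6
Reactants: 14 2-(3-benzyloxy-4-methoxyphenyl)-5,8-dihydroxy-6,7-dimethoxychromen-4-one
Product: 16 2-(3-benzyloxy-4-methoxyphenyl)-5,6-dihydroxy-7,8-dimethoxychromen-4-one, via ring-opened diketone 15 (not isolated)
Conditions: 3 M aq. HCl–1,4-dioxane (1:1), 100 °C, degassed, Ar
Reagents that add atoms: none
Why: Wessely–Moser rearrangement: acid-catalysed addition of water at C2 opens ring C to diketone 15, in which the former 5-OH and the former ring oxygen are both ortho to the acyl group, and recyclisation through the former 5-oxygen is expected to win at equilibrium because only the 5,6-diol gains the cooperative hydrogen-bond chain 6-OH···5-OH···O=C4 (the same sense as the classical 5,7,8 to 5,6,7 drift), while aryl methyl and benzyl ethers tolerate hot dilute hydrochloric acid and unconverted 14 can be returned to the same conditions.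

Step 7
Reactants: 16 2-(3-benzyloxy-4-methoxyphenyl)-5,6-dihydroxy-7,8-dimethoxychromen-4-one
Product: 17 5,6,3'-trihydroxy-7,8,4'-trimethoxyflavone
Conditions: H2 (1 atm), 10% Pd/C, EtOAc–MeOH, rt
Reagents that add atoms: none
Why: Palladium-catalysed hydrogenolysis of the aryl benzyl ether at 1 atm and room temperature, conditions under which the flavone C2=C3 bond, the carbonyl group and the methyl ethers are not reduced or cleaved.

Compound list
1 | 3-hydroxy-4-methoxyacetophenone | CC(=O)c1ccc(OC)c(O)c1 | starting material
2 | benzyl bromide | BrCc1ccccc1 | starting material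
3 | 3-benzyloxy-4-methoxyacetophenone | CC(=O)c1ccc(OC)c(OCc2ccccc2)c1 | intermediate
4 | ethyl acetate | CCOC(C)=O | starting material
5 | 1-(3-benzyloxy-4-methoxyphenyl)butane-1,3-dione | CC(=O)CC(=O)c1ccc(OC)c(OCc2ccccc2)c1 | intermediate
6 | ethyl formate | CCOC=O | starting material
7 | 5-(3-benzyloxy-4-methoxyphenyl)-3,5-dioxopentanal (formyl diketone, not isolated) | O=CCC(=O)CC(=O)c1ccc(OC)c(OCc2ccccc2)c1 | intermediate
8 | 2-(3-benzyloxy-4-methoxyphenyl)-4H-pyran-4-one | COc1ccc(-c2cc(=O)cco2)cc1OCc1ccccc1 | intermediate
9 | dimethyl squarate (3,4-dimethoxycyclobut-3-ene-1,2-dione) | COC1=C(OC)C(=O)C1=O | starting material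
10 | [6-(3-benzyloxy-4-methoxyphenyl)-4-oxo-4H-pyran-2-yl]lithium (6-lithiopyranone, not isolated) | [Li]c1cc(=O)cc(-c2ccc(OC)c(OCc3ccccc3)c2)o1 | intermediate
11 | (±)-4-[6-(3-benzyloxy-4-methoxyphenyl)-4-oxo-4H-pyran-2-yl]-4-hydroxy-2,3-dimethoxycyclobut-2-en-1-one (racemic) | COC1=C(OC)C(O)(c2cc(=O)cc(-c3ccc(OC)c(OCc4ccccc4)c3)o2)C1=O | intermediate
12 | (3Z)-4-[6-(3-benzyloxy-4-methoxyphenyl)-4-oxo-4H-pyran-2-yl]-4-hydroxy-2,3-dimethoxybuta-1,3-dien-1-one (vinylketene, not isolated) | O=C=C(OC)/C(OC)=C(/O)c1cc(=O)cc(-c2ccc(OC)c(OCc3ccccc3)c2)o1 | intermediate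
13 | 2-(3-benzyloxy-4-methoxyphenyl)-8-hydroxy-6,7-dimethoxy-4aH-chromene-4,5-dione (racemic at C4a, not isolated) | COc1ccc(C2=CC(=O)C3C(=O)C(OC)=C(OC)C(O)=C3O2)cc1OCc1ccccc1 | intermediate
14 | 2-(3-benzyloxy-4-methoxyphenyl)-5,8-dihydroxy-6,7-dimethoxychromen-4-one | COc1ccc(-c2cc(=O)c3c(O)c(OC)c(OC)c(O)c3o2)cc1OCc1ccccc1 | intermediate
15 | 1-(3-benzyloxy-4-methoxyphenyl)-3-(2,3,6-trihydroxy-4,5-dimethoxyphenyl)propane-1,3-dione (ring-opened diketone, not isolated) | COc1ccc(C(=O)CC(=O)c2c(O)c(OC)c(OC)c(O)c2O)cc1OCc1ccccc1 | intermediate
16 | 2-(3-benzyloxy-4-methoxyphenyl)-5,6-dihydroxy-7,8-dimethoxychromen-4-one | COc1ccc(-c2cc(=O)c3c(O)c(O)c(OC)c(OC)c3o2)cc1OCc1ccccc1 | intermediate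
17 | 5,6,3'-trihydroxy-7,8,4'-trimethoxyflavone | COc1ccc(-c2cc(=O)c3c(O)c(O)c(OC)c(OC)c3o2)cc1O | target

Total step count: 7. Longest linear sequence: 7 steps (1 to 17); compounds 2, 4, 6 and 9 enter as purchased materials.

Steps most likely to fail

Step 5. Part of the material may open with the hydroxyl turned inward, so that the ketene is captured as a butenolide; the vinylketene may oligomerise before it closes onto the pyranone; and the hydroquinone may be oxidised at the reaction temperature. The fallback changes the species that is thermolysed from the free carbinol to its silyl ether. Setting out from 8, the lithium alkoxide formed under the conditions of step 4 would be trapped in the flask with TMSCl to give (±)-4-[6-(3-benzyloxy-4-methoxyphenyl)-4-oxo-4H-pyran-2-yl]-2,3-dimethoxy-4-(trimethylsilyloxy)cyclobut-2-en-1-one F1. Thermolysis in toluene at 110 °C should then give 2-(3-benzyloxy-4-methoxyphenyl)-5-hydroxy-6,7-dimethoxy-8-(trimethylsilyloxy)chromen-4-one F2, because the silyloxy group still rotates outward, the ketene cannot be trapped internally and the para-oxygen is masked against oxidation. Dilute HCl in THF would remove the silyl group, and the fallback comes back to the route at 14.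

Step 6. The equilibration between the two modes of reclosure may stop at a mixture or stay on the side of 14, ring opening may be slow, and hot acid may erode the benzyl ether (harmless, since step 7 removes it). The fallback sets the pattern by two regioselective functional-group operations instead of an equilibrium. Setting out from 14, the unchelated 8-hydroxyl would be methylated selectively (Me2SO4, 1.05 equiv, K2CO3, acetone, Ar), the 5-hydroxyl being held by the C4 carbonyl, to give 2-(3-benzyloxy-4-methoxyphenyl)-5-hydroxy-6,7,8-trimethoxychromen-4-one F3. Anhydrous AlBr3 in MeCN should then cleave the 6-methoxyl, to which the aluminium phenoxide at O5 delivers the Lewis acid (the ortho-directed demethylation used for 5-hydroxy-6-methoxyflavones), and remove the benzyl ether in the same operation. The fallback comes back to the route at target 17.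

Step 4. Deprotonation at C3 or C5 may compete with C6, and the lithiated pyranone may add to unmetalated 8 before it meets the squarate. The fallback replaces C–H lithiation by halogen–metal exchange from a regiodefined iodide. Setting out from 8, zincation next to the ring oxygen with a hindered TMP–zinc amide, under the conditions used for zincating chromones at that position, would give the stable organozinc [6-(3-benzyloxy-4-methoxyphenyl)-4-oxo-4H-pyran-2-yl]zinc chloride F4. Iodolysis would give 2-(3-benzyloxy-4-methoxyphenyl)-6-iodo-4H-pyran-4-one F5, whose regiochemistry can be checked before it is committed. Iodine–magnesium exchange (i-PrMgCl·LiCl, THF, −40 °C) would give [6-(3-benzyloxy-4-methoxyphenyl)-4-oxo-4H-pyran-2-yl]magnesium chloride F6, which adds to 9 at low temperature, and the fallback comes back to the route at 11.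

Further compounds
F1 | step 5 | (±)-4-[6-(3-benzyloxy-4-methoxyphenyl)-4-oxo-4H-pyran-2-yl]-2,3-dimethoxy-4-(trimethylsilyloxy)cyclobut-2-en-1-one (racemic) | COC1=C(OC)C(O[Si](C)(C)C)(c2cc(=O)cc(-c3ccc(OC)c(OCc4ccccc4)c3)o2)C1=O
F2 | step 5 | 2-(3-benzyloxy-4-methoxyphenyl)-5-hydroxy-6,7-dimethoxy-8-(trimethylsilyloxy)chromen-4-one | COc1ccc(-c2cc(=O)c3c(O)c(OC)c(OC)c(O[Si](C)(C)C)c3o2)cc1OCc1ccccc1
F3 | step 6 | 2-(3-benzyloxy-4-methoxyphenyl)-5-hydroxy-6,7,8-trimethoxychromen-4-one | COc1ccc(-c2cc(=O)c3c(O)c(OC)c(OC)c(OC)c3o2)cc1OCc1ccccc1
F4 | step 4 | [6-(3-benzyloxy-4-methoxyphenyl)-4-oxo-4H-pyran-2-yl]zinc chloride | Cl[Zn]c1cc(=O)cc(-c2ccc(OC)c(OCc3ccccc3)c2)o1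
F5 | step 4 | 2-(3-benzyloxy-4-methoxyphenyl)-6-iodo-4H-pyran-4-one | COc1ccc(-c2cc(=O)cc(I)o2)cc1OCc1ccccc1
F6 | step 4 | [6-(3-benzyloxy-4-methoxyphenyl)-4-oxo-4H-pyran-2-yl]magnesium chloride | Cl[Mg]c1cc(=O)cc(-c2ccc(OC)c(OCc3ccccc3)c2)o1
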